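5.94 s is the number your next run hangs on: the substrate half-life in the east run, read between 10.0 s and 20.0 s, while the substrate falls from 38.2% to 11.9% of the charge.

| flask | substrate | partner | initiator | remark | time |
|---|---|---|---|---|---|
| south | 12 mM | 1.1 equiv | 5 mol% | run made earlier |  |
| east | 19 mM | 1.1 equiv | 5 mol% | run made earlier |  |
| flask | 25 mM | 1.10 equiv | 5 mol% |  | 2.0 min |

| run | time / s | target / % | side product / % | substrate / % |
|---|---|---|---|---|
| south | 10.0 | 46.1 | 6.1 | 47.8 |
| south | 12.0 | 51.7 | 7.5 | 40.6 |
| south | 20.0 | 67.2 | 12.5 | 19.9 |
| south | 30.0 | 75.7 | 16.5 | 8.5 |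
| south | 40.0 | 78.7 | 18.1 | 3.5 |
| south | 60.0 | 81.2 | 19.4 | 0 |
| south | 80.0 | 80.9 | 18.7 | 0.6 |
| east | 10.0 | 52.9 | 10.3 | 38.2 |
| east | 12.0 | 58.4 | 12.3 | 30.2 |
| east | 20.0 | 70.3 | 18.7 | 11.9 |
| east | 30.0 | 75.5 | 20.8 | 3.5 |
| east | 50.0 | 77.6 | 23.3 | 0 |
| east | 80.0 | 77.7 | 22.3 | 0 |

(standard deviation of a reading: 0.3 percentage points)

- the target in the flask at 2.0 min, as a percentage of the substrate charged
- the side product in the flask at 2.0 min, as a percentage of the substrate charged

- percent here means substrate units held: one side product counts as two

The decision is whether to keep 2.0 min for the new flask or spend effort on the time. Count the halvings allowed, the time granted divided by the substrate half-life: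

halvings allowed = 120 s / 5.94 s = 20.2

fraction of the substrate reckoned left, if that half-life holds = 8.35 × 10⁻⁷

The south run reads 7.91 s, longer than the east value. In these two readings the half-life shortens from the south run to the east run as the substrate charge rises, with partner and initiator held in equivalents, so I expect the east value to be a cautious one for the flask. Keep the time, then, and read the run for its split. The last readings give side product at 18.7% in the south run and 22.3% in the east run.

The forecast gives 75% target and 25% side product, and says of the time: “By 2.0 min the reaction is therefore long finished.”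

The flask gives 75.3% target and 24.7% side product.

    initiator → 2 initiating radical (k = 0.00330 s⁻¹)
    substrate + initiating radical → capped initiator + first chain carrier (k = 5.30 × 10⁵ L mol⁻¹ s⁻¹)
    partner + first chain carrier → target + second chain carrier (k = 13000 L mol⁻¹ s⁻¹)
    substrate + second chain carrier → by-product + first chain carrier (k = 94000 L mol⁻¹ s⁻¹)
    2 second chain carrier → ended chains (k = 3.00 × 10⁶ L mol⁻¹ s⁻¹)
    substrate + target → side product (k = 1.60 L mol⁻¹ s⁻¹)

Left for 20.0 min, the flask still holds 75.3% target. At 0.200 min the count allows 2.02 halvings, which reckons 24.7% of the substrate left, and the flask then holds 24.0% substrate. A neighbour flask charged with 0.440 equiv of partner is granted the same 20.2 halvings, but there the partner is the limiting reagent: it stands at 0% at 2.00 min, and that neighbour flask still holds 19.3% substrate.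

Readings and results are calculated with constants of no real substance, and the scatter is random.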